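The side chain is cut between C3' and C4' (C1' = acetoxy carbinol carbon on quaternary C5 of the cyclopentenone ring), so that C1'–C3' maps onto acrolein and C4'–C15' onto 1-bromododecane. The key step exploits C3' being the terminus of a vinyl carbinol: 9-BBN reverses the native acceptor polarity of this acrolein β-carbon and parks the ring C1 carbonyl as a borinate, and a Pd-catalysed alkyl–alkyl Suzuki coupling then unites two formerly electrophilic sp3 carbons in one flask. The precursor is the acetonide-locked cyclopentenone bearing a three-carbon allylic acetate at C5, from an aldol reaction that sets C5 and C1'.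

Key step: step 2

Assumption: (4S,5S)-4,5-O-isopropylidene-4,5-dihydroxycyclopent-2-en-1-one (1) is taken as a purchasable, ribose-derived building block. The spatial arrangement at C5 stays the same from 5 to 12; its R/S descriptor changes only because the CIP priorities of its neighbours change.

Step 1
Reactants: 1 (4S,5S)-4,5-O-isopropylidene-4,5-dihydroxycyclopent-2-en-1-one; 2 acrolein
Product: 5 (4S,5R)-5-[(1S)-1-acetoxyprop-2-en-1-yl]-4,5-(isopropylidenedioxy)cyclopent-2-en-1-one, via lithium enolate 3 (not isolated), via lithium aldolate 4 (not isolated)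
Conditions: LDA, THF, −78 °C; 2, −78 °C; then Ac2O, −78 → 0 °C
Reagents that add atoms: acetic anhydride CC(=O)OC(C)=O
Why: Kinetic α'-deprotonation gives enolate 3 (loss of O-4 would give an antiaromatic cyclopentadienone, so it should persist at −78 °C), and a lithium aldol addition through a Zimmerman–Traxler chair on the convex face anti to the dioxolane, with the vinyl group equatorial, should set C5 (side chain anti to the acetonide) and C1' (S) together, after which in situ O-acetylation of aldolate 4 blocks retro-aldol equilibration.

Step 2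
Reactants: 5 (4S,5R)-5-[(1S)-1-acetoxyprop-2-en-1-yl]-4,5-(isopropylidenedioxy)cyclopent-2-en-1-one; 6 1-bromododecane
Product: 9 ring C1 allylic alcohol carrying the complete (1S)-1-acetoxypentadecyl chain (C4/C5/C1' as in 5; C1 epimers), via bis(9-BBN) adduct 7 (not isolated), via coupled O-boryl borinate 8 (not isolated)
Conditions: 9-BBN (2.4 equiv), THF, 0 °C → rt; then Pd(OAc)2 (5 mol%), PCy3 (10 mol%), K3PO4·H2O, 6, degassed THF, rt; aq. NH4Cl work-up
Reagents that add atoms: none
Why: 9-BBN adds syn and anti-Markovnikov to the vinyl group, placing boron on the terminal carbon C3', and at the same time reduces the enone carbonyl 1,2 to the borinate, so 7 carries no enone that could intercept alkyl–Pd or borane species. Hydroxide from K3PO4·H2O forms the borate, Pd(0)/PCy3 adds oxidatively to 1-bromododecane by an SN2-type path, and transmetalation of the primary alkyl group followed by reductive elimination forms the C3'–C4' sp3–sp3 bond. The closest known reaction type is the room-temperature B-alkyl Suzuki–Miyaura coupling of B-alkyl-9-BBN reagents with primary alkyl bromides that carry β-hydrogens. No ring is closed; the only new stereocentre is the ring carbinol carbon C1, which is left uncontrolled because step 3 removes it. The step needs terminal regioselectivity in the hydroboration (secured by the bulk of 9-BBN and by the monosubstituted alkene reacting far faster than the cis-disubstituted ring alkene), survival of acetate and acetonide (both inert to 9-BBN and to hydrated phosphate at room temperature) and suppression of β-hydride elimination (secured by the bulky, electron-rich PCy3).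

Step 3
Reactants: 9 ring C1 allylic alcohol (C1 epimers)
Product: 10 (4S,5S)-5-[(1S)-1-acetoxypentadecyl]-4,5-(isopropylidenedioxy)cyclopent-2-en-1-one
Conditions: Dess–Martin periodinane, NaHCO3, CH2Cl2, 0 °C → rt
Reagents that add atoms: none
Why: Dess–Martin oxidation of the secondary allylic alcohol should restore the cyclopentenone from both C1 epimers, while the acetate, the acetonide and the fully substituted C5 are not affected.

Step 4
Reactants: 10 (4S,5S)-5-[(1S)-1-acetoxypentadecyl]-4,5-(isopropylidenedioxy)cyclopent-2-en-1-one
Product: 11 (4S,5R)-5-[(1S)-1-acetoxypentadecyl]-4,5-dihydroxycyclopent-2-en-1-one (4,5-cis diol)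
Conditions: TFA–H2O (4:1), 0 °C → rt
Reagents that add atoms: none
Why: Acid-catalysed acetal hydrolysis should release the cis-4,5-diol without touching a stereocentre, and the secondary acetate should survive cold aqueous TFA.

Step 5
Reactants: 11 (4S,5R)-5-[(1S)-1-acetoxypentadecyl]-4,5-dihydroxycyclopent-2-en-1-one
Product: 12 (4R,5S)-4-acetoxy-5-[(1S)-1-acetoxypentadecyl]-5-hydroxycyclopent-2-en-1-one
Conditions: PPh3, DIAD, AcOH, THF, 0 °C → rt
Reagents that add atoms: acetic acid CC(=O)O
Why: In this Mitsunobu reaction the secondary allylic C4–OH is activated as its oxyphosphonium ion and displaced by acetate with inversion (SN2) to give the 4,5-trans arrangement (4R), while the tertiary C5–OH cannot be displaced and, being cis, cannot close an epoxide.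

Compound list
1 | (3aS,6aS)-2,2-dimethyl-3a,6a-dihydro-4H-cyclopenta[d][1,3]dioxol-4-one, i.e. (4S,5S)-4,5-O-isopropylidene-4,5-dihydroxycyclopent-2-en-1-one | O=C1C=C[C@@H]2OC(C)(C)O[C@H]12 | starting material
2 | acrolein (prop-2-enal) | C=CC=O | starting material
3 | lithium enolate of 1 (C1–C5 enolate, C4 unchanged; not isolated) | [Li+].[O-]C1=C2OC(C)(C)O[C@H]2C=C1 | intermediate
4 | lithium aldolate: lithium alkoxide of the (1'S)-1-hydroxyprop-2-enyl adduct at C5, side chain anti to the dioxolane (not isolated) | C=C[C@H]([O-])[C@]12OC(C)(C)O[C@H]1C=CC2=O.[Li+] | intermediate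
5 | (4S,5R)-5-[(1S)-1-acetoxyprop-2-en-1-yl]-4,5-(isopropylidenedioxy)cyclopent-2-en-1-one | C=C[C@H](OC(C)=O)[C@]12OC(C)(C)O[C@H]1C=CC2=O | intermediate
6 | 1-bromododecane | CCCCCCCCCCCCBr | starting material
7 | bis(9-BBN) adduct of 5: B-alkyl-9-BBN at C3' and O-(9-BBN) borinate of the ring C1 carbinol (C1 epimers; not isolated) | C(C[C@H](OC(C)=O)[C@]12OC(C)(C)O[C@H]1C=CC2OB1C2CCCC1CCC2)B1C2CCCC1CCC2 | intermediate
8 | C3'–C4' coupled O-(9-BBN) borinate of the ring C1 carbinol (C1 epimers; not isolated) | CCCCCCCCCCCCCC[C@H](OC(C)=O)[C@]12OC(C)(C)O[C@H]1C=CC2OB1C2CCCC1CCC2 | intermediate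
9 | 5-[(1S)-1-acetoxypentadecyl]-4,5-(isopropylidenedioxy)cyclopent-2-en-1-ol, C4/C5/C1' as in 5, C1 carbinol as epimer mixture | CCCCCCCCCCCCCC[C@H](OC(C)=O)[C@]12OC(C)(C)O[C@H]1C=CC2O | intermediate
10 | (4S,5S)-5-[(1S)-1-acetoxypentadecyl]-4,5-(isopropylidenedioxy)cyclopent-2-en-1-one | CCCCCCCCCCCCCC[C@H](OC(C)=O)[C@]12OC(C)(C)O[C@H]1C=CC2=O | intermediate
11 | (4S,5R)-5-[(1S)-1-acetoxypentadecyl]-4,5-dihydroxycyclopent-2-en-1-one (4,5-cis diol) | CCCCCCCCCCCCCC[C@H](OC(C)=O)[C@@]1(O)C(=O)C=C[C@@H]1O | intermediate
12 | (4R,5S)-4-acetoxy-5-[(1S)-1-acetoxypentadecyl]-5-hydroxycyclopent-2-en-1-one | CCCCCCCCCCCCCC[C@H](OC(C)=O)[C@@]1(O)C(=O)C=C[C@H]1OC(C)=O | target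

Total step count: 5. Longest linear sequence: 5 steps (1 → 5 → 9 → 10 → 11 → 12).

Steps most likely to fail

Step 2. The coupling may stall through Pd(0)-induced ionisation of the ring allylic C1–O–boron unit, β-hydride elimination from the alkyl–palladium species, or hydroboration of the ring alkene by excess 9-BBN. The fallback sets out from 5 and returns at 9. Compound 5 is hydroborated with 9-BBN as before (giving 7) but worked up oxidatively (H2O2, pH 7 phosphate buffer) to the diol with a primary C3' hydroxyl and the ring C1 carbinol F1. The primary hydroxyl alone is converted into the primary iodide F2 (I2, PPh3, imidazole, CH2Cl2, 0 °C). The iodide is then displaced by lithium didodecylcuprate (from 6 via dodecyllithium and CuI; excess to allow for the free ring hydroxyl; Et2O, −78 → −20 °C). This classical cuprate SN2 alkylation forms the same C3'–C4' bond with the side-chain terminus as the electrophile and should give 9.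

Step 5. Substitution at C4 next to the quaternary C5 may be slow, and the cis-diol may be tied up as a cyclic dioxaphosphorane, so that the diol is returned or acetate is delivered without inversion. The fallback sets out from 11 and returns at 12. The secondary C4 hydroxyl is sulfonylated selectively (Tf2O, pyridine, CH2Cl2, −30 °C) to the C4 triflate F3. The isolated triflate is displaced with CsOAc/18-crown-6 (toluene, rt) in a separate SN2 step with inversion; the tertiary hydroxyl is not sulfonylated and, being cis, cannot close an epoxide.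

Step 1. The small vinyl group may discriminate poorly between the equatorial and axial positions of the chair transition state, lowering the C1' selectivity, and trapping of the hindered aldolate may be incomplete, allowing retro-aldol erosion. The fallback sets out from 1 and returns at 5. The aldol reaction is quenched at −78 °C with aqueous NH4Cl and the two C1' epimeric alcohols are separated. The (1'S)-alcohol F4 is acetylated (Ac2O, DMAP, pyridine) to 5. The (1'R)-alcohol F5 is converted into the same acetate 5 by Mitsunobu esterification with acetic acid (PPh3, DIAD, THF), which inverts C1', so both epimers converge.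

Further compounds
F1 | step 2 | 5-[(1S)-1-acetoxy-3-hydroxypropyl]-4,5-(isopropylidenedioxy)cyclopent-2-en-1-ol, C4/C5/C1' as in 5, C1 epimers | OCC[C@H](OC(C)=O)[C@]12OC(C)(C)O[C@H]1C=CC2O
F2 | step 2 | 5-[(1S)-1-acetoxy-3-iodopropyl]-4,5-(isopropylidenedioxy)cyclopent-2-en-1-ol, C4/C5/C1' as in 5, C1 epimers | ICC[C@H](OC(C)=O)[C@]12OC(C)(C)O[C@H]1C=CC2O
F3 | step 5 | (4S,5S)-5-[(1S)-1-acetoxypentadecyl]-5-hydroxy-4-(trifluoromethylsulfonyloxy)cyclopent-2-en-1-one | CCCCCCCCCCCCCC[C@H](OC(C)=O)[C@@]1(O)C(=O)C=C[C@@H]1OS(=O)(=O)C(F)(F)F
F4 | step 1 | (4S,5S)-5-[(1S)-1-hydroxyprop-2-en-1-yl]-4,5-(isopropylidenedioxy)cyclopent-2-en-1-one | C=C[C@H](O)[C@]12OC(C)(C)O[C@H]1C=CC2=O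
F5 | step 1 | (4S,5S)-5-[(1R)-1-hydroxyprop-2-en-1-yl]-4,5-(isopropylidenedioxy)cyclopent-2-en-1-one | C=C[C@@H](O)[C@]12OC(C)(C)O[C@H]1C=CC2=O
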